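**Retrosynthetic overview**

1. Isochromene locants (O2, C1–C8a) are used for the same atoms in all intermediates. The pyran ring O2–C1–C8a=C4a–C4=C3 is a 2H-pyran, the valence tautomer of the 1-oxatriene O=C3–C4=C4a–C8a=C1, and is opened first (retro-oxa-6π).
2. The trienone is traced back by retro-elimination of MeOH at C4a and a retro-Claisen cut of C4–C4a to a 2-(hydroxymethyl)-3-methoxycyclohex-2-enone and (E)-2-ethoxypenta-1,3-diene. The enabling feature is the allylic array O2–C1–C8a=C4a with a leaving group on C4a (1,3-dione level at C8/C4a), and the C8 ketone, which makes the closed dienol ether O2–C3=C4–C4a=C8a–C8=O the thermodynamic sink.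
3. The hydroxymethyl enone comes from the C8/C4a 1,3-dione by O-methylation, C8a iodination and Stille hydroxymethylation. The hindered C7 ester is installed earlier with an aroyl triflate made from 2,4-dihydroxy-6-methylbenzaldehyde.
4. The dione comes from (R)-carvone: trans-epoxidation and hydrolysis set C6 and C7, and the isopropenyl-bearing C4a, after serving as the control element, is degraded (Criegee) to the C4a carbonyl.
5. Ring order: the carbocycle (chiral pool) and the arene (purchased) are present from the start; the pyran is the only ring made and is closed last.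

Key step: step 16

Remark: the 1,3-dione intermediate is drawn as its diketo tautomer and is assumed to react as the enol or enolate.

**Route**

Step 1
Reactants: 1 2,4-dihydroxy-6-methylbenzaldehyde
Product: 2 2-hydroxy-6-methyl-4-[(triisopropylsilyl)oxy]benzaldehyde
Conditions: TIPSCl (1.05 equiv), imidazole, DMF, 0 °C to rt
Reagents that add atoms: triisopropylsilyl chloride, CC(C)[Si](Cl)(C(C)C)C(C)C
Why: Selective O-silylation should occur at the 4-hydroxyl because the 2-hydroxyl is held in a hydrogen bond to the formyl group.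

Step 2
Reactants: 2 2-hydroxy-6-methyl-4-[(triisopropylsilyl)oxy]benzaldehyde
Product: 3 2-methoxy-6-methyl-4-[(triisopropylsilyl)oxy]benzaldehyde
Conditions: MeI, Ag2O, MeCN, rt, dark
Reagents that add atoms: iodomethane, CI
Why: Ag2O-mediated Williamson methylation alkylates the chelated phenol under non-basic conditions that should leave the aryl silyl ether intact.

Step 3
Reactants: 3 2-methoxy-6-methyl-4-[(triisopropylsilyl)oxy]benzaldehyde
Product: 4 2-methoxy-6-methyl-4-[(triisopropylsilyl)oxy]benzoic acid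
Conditions: NaClO2, NaH2PO4, 2-methylbut-2-ene, t-BuOH/H2O, rt
Reagents that add atoms: sodium chlorite, [Na+].[O-]Cl=O
Why: Pinnick oxidation converts the hindered, electron-rich aldehyde to the acid while 2-methylbut-2-ene scavenges hypochlorous acid and so prevents ring chlorination.

Step 4
Reactants: 4 2-methoxy-6-methyl-4-[(triisopropylsilyl)oxy]benzoic acid
Product: 5 2-methoxy-6-methyl-4-[(triisopropylsilyl)oxy]benzoyl chloride
Conditions: 1-chloro-N,N,2-trimethylprop-1-en-1-amine (1.2 equiv), CH2Cl2, 0 °C to rt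
Reagents that add atoms: 1-chloro-N,N,2-trimethylprop-1-en-1-amine, CC(C)=C(Cl)N(C)C
Why: The α-chloroenamine forms the acid chloride under neutral conditions without HCl, which should preserve the aryl silyl ether.

Step 5
Reactants: 6 tributyl(1-ethoxyvinyl)stannane; 7 (E)-1-bromoprop-1-ene
Product: 8 (3E)-2-ethoxypenta-1,3-diene
Conditions: Pd(PPh3)4 (3 mol %), diglyme, 80 °C, sealed vessel; product distilled off
Reagents that add atoms: none
Why: Stille coupling of an α-alkoxyvinylstannane with a vinyl bromide proceeds with retention of the E geometry and should give the 2-alkoxydiene needed as enol-ether partner.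

Step 6
Reactants: 9 (R)-carvone
Product: 10 (1R,4R,6R)-1-methyl-4-(prop-1-en-2-yl)-7-oxabicyclo[4.1.0]heptan-2-one
Conditions: 30% aq. H2O2, NaOH (cat.), MeOH, 0 °C
Reagents that add atoms: hydrogen peroxide, OO
Why: Weitz–Scheffer nucleophilic epoxidation touches only the enone, and hydroperoxide adds to C6 anti to the isopropenyl group on C4a, so the epoxide oxygen should be trans to that group and fix C6 and C7.

Step 7
Reactants: 10 (1R,4R,6R)-1-methyl-4-(prop-1-en-2-yl)-7-oxabicyclo[4.1.0]heptan-2-one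
Product: 11 (2R,3S,5R)-2,3-dihydroxy-2-methyl-5-(prop-1-en-2-yl)cyclohexan-1-one
Conditions: HClO4 (0.5 M aq.), THF, rt
Reagents that add atoms: water, O
Why: Acid-catalysed epoxide hydrolysis should open the α,β-epoxy ketone by SN2 attack of water at the secondary β-carbon C6 with inversion, leaving the tertiary C7–O bond intact and giving the trans-diol.

Step 8
Reactants: 11 (2R,3S,5R)-2,3-dihydroxy-2-methyl-5-(prop-1-en-2-yl)cyclohexan-1-one
Product: 12 (2R,3S,5R)-3-[(tert-butyldimethylsilyl)oxy]-2-hydroxy-2-methyl-5-(prop-1-en-2-yl)cyclohexan-1-one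
Conditions: TBSOTf (1.1 equiv), 2,6-lutidine, CH2Cl2, −78 °C
Reagents that add atoms: tert-butyldimethylsilyl triflate, CC(C)(C)[Si](C)(C)OS(=O)(=O)C(F)(F)F
Why: Silylation at low temperature should discriminate the secondary C6 hydroxyl from the tertiary C7 hydroxyl on steric grounds.

Step 9
Reactants: 12 (2R,3S,5R)-3-[(tert-butyldimethylsilyl)oxy]-2-hydroxy-2-methyl-5-(prop-1-en-2-yl)cyclohexan-1-one
Product: 15 (1R,3S,4R)-3-[(tert-butyldimethylsilyl)oxy]-4-hydroxy-4-methyl-5-oxocyclohexyl acetate, via methoxy hydroperoxide 13 (not isolated), via peracetate 14 (not isolated)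
Conditions: O3, CH2Cl2/MeOH, −78 °C; then Ac2O, Et3N, DMAP (cat.), 0 °C to rt
Reagents that add atoms: ozone, [O-][O+]=O; methanol, CO
Why: Ozonolysis in methanol followed by Criegee rearrangement of the O-acetylated α-methoxy hydroperoxide should replace the isopropenyl group by acetoxy with retention at C4a, because the ring carbon migrates to oxygen with its configuration intact.

Step 10
Reactants: 15 (1R,3S,4R)-3-[(tert-butyldimethylsilyl)oxy]-4-hydroxy-4-methyl-5-oxocyclohexyl acetate; 5 2-methoxy-6-methyl-4-[(triisopropylsilyl)oxy]benzoyl chloride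
Product: 17 (1R,2S,4R)-4-(acetyloxy)-2-[(tert-butyldimethylsilyl)oxy]-1-methyl-6-oxocyclohexyl 2-methoxy-6-methyl-4-[(triisopropylsilyl)oxy]benzoate, via aroyl triflate 16 (not isolated)
Conditions: AgOTf (1.6 equiv), 2,6-di-tert-butylpyridine, CH2Cl2, −40 to 0 °C
Reagents that add atoms: none
Why: The mixed carboxylic–triflic anhydride acylates through a slim, acylium-like electrophile, the established way to esterify a 2,6-disubstituted benzoic acid with a tertiary alcohol, and the C7–O bond is not broken so its configuration is kept.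

Step 11
Reactants: 17 (1R,2S,4R)-4-(acetyloxy)-2-[(tert-butyldimethylsilyl)oxy]-1-methyl-6-oxocyclohexyl 2-methoxy-6-methyl-4-[(triisopropylsilyl)oxy]benzoate
Product: 18 (1R,2S,4R)-2-[(tert-butyldimethylsilyl)oxy]-4-hydroxy-1-methyl-6-oxocyclohexyl 2-methoxy-6-methyl-4-[(triisopropylsilyl)oxy]benzoate
Conditions: K2CO3 (0.2 equiv), MeOH, 0 °C
Reagents that add atoms: none
Why: Zemplén-type methanolysis should remove the unhindered secondary acetate much faster than it attacks the 2,6-disubstituted aroyl ester or the bulky aryl silyl ether.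

Step 12
Reactants: 18 (1R,2S,4R)-2-[(tert-butyldimethylsilyl)oxy]-4-hydroxy-1-methyl-6-oxocyclohexyl 2-methoxy-6-methyl-4-[(triisopropylsilyl)oxy]benzoate
Product: 19 (1R,2S)-2-[(tert-butyldimethylsilyl)oxy]-1-methyl-4,6-dioxocyclohexyl 2-methoxy-6-methyl-4-[(triisopropylsilyl)oxy]benzoate
Conditions: Dess–Martin periodinane, CH2Cl2, rt
Reagents that add atoms: none
Why: Dess–Martin oxidation of the β-hydroxy ketone gives the 1,3-dione under non-basic conditions, so the β-silyloxy group on C6 should not be eliminated.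

Step 13
Reactants: 19 (1R,2S)-2-[(tert-butyldimethylsilyl)oxy]-1-methyl-4,6-dioxocyclohexyl 2-methoxy-6-methyl-4-[(triisopropylsilyl)oxy]benzoate
Product: 20 (1R,6S)-6-[(tert-butyldimethylsilyl)oxy]-4-methoxy-1-methyl-2-oxocyclohex-3-en-1-yl 2-methoxy-6-methyl-4-[(triisopropylsilyl)oxy]benzoate
Conditions: Me2SO4, K2CO3, acetone, rt
Reagents that add atoms: dimethyl sulfate, COS(=O)(=O)OC
Why: O-Alkylation of the ambident 1,3-dione enolate should occur at the oxygen on C4a, remote from the quaternary C7, as is usual for 4,4-disubstituted cyclohexane-1,3-diones, with any minor regioisomer removed by chromatography.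

Step 14
Reactants: 20 (1R,6S)-6-[(tert-butyldimethylsilyl)oxy]-4-methoxy-1-methyl-2-oxocyclohex-3-en-1-yl 2-methoxy-6-methyl-4-[(triisopropylsilyl)oxy]benzoate
Product: 21 (1R,6S)-6-[(tert-butyldimethylsilyl)oxy]-3-iodo-4-methoxy-1-methyl-2-oxocyclohex-3-en-1-yl 2-methoxy-6-methyl-4-[(triisopropylsilyl)oxy]benzoate
Conditions: NIS (1.05 equiv), MeCN, 0 °C to rt, dark
Reagents that add atoms: N-iodosuccinimide, O=C1CCC(=O)N1I
Why: Electrophilic α-iodination of the push–pull enol ether should take place at C8a, the nucleophilic carbon of the vinylogous ester, faster than at the ester-deactivated arene.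

Step 15
Reactants: 21 (1R,6S)-6-[(tert-butyldimethylsilyl)oxy]-3-iodo-4-methoxy-1-methyl-2-oxocyclohex-3-en-1-yl 2-methoxy-6-methyl-4-[(triisopropylsilyl)oxy]benzoate
Product: 22 (1R,6S)-6-[(tert-butyldimethylsilyl)oxy]-3-(hydroxymethyl)-4-methoxy-1-methyl-2-oxocyclohex-3-en-1-yl 2-methoxy-6-methyl-4-[(triisopropylsilyl)oxy]benzoate
Conditions: Bu3SnCH2OH, Pd(PPh3)4 (10 mol %), 1,4-dioxane, 90 °C
Reagents that add atoms: (tributylstannyl)methanol, CCCC[Sn](CCCC)(CCCC)CO
Why: Stille coupling of the vinyl iodide with (tributylstannyl)methanol should install C1 with its oxygen directly at the alcohol oxidation level.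

Step 16
Reactants: 22 (1R,6S)-6-[(tert-butyldimethylsilyl)oxy]-3-(hydroxymethyl)-4-methoxy-1-methyl-2-oxocyclohex-3-en-1-yl 2-methoxy-6-methyl-4-[(triisopropylsilyl)oxy]benzoate; 8 (3E)-2-ethoxypenta-1,3-diene
Product: 27 (6S,7R)-6-[(tert-butyldimethylsilyl)oxy]-7-methyl-8-oxo-3-[(1E)-prop-1-en-1-yl]-5,6,7,8-tetrahydro-1H-isochromen-7-yl 2-methoxy-6-methyl-4-[(triisopropylsilyl)oxy]benzoate, via mixed ketal 23 (not isolated), via allyl dienyl ether 24 (not isolated), via Claisen ketone 25 (not isolated), via oxatriene 26 (not isolated)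
Conditions: 8 (4 equiv), 2,4-dinitrophenol (10 mol %), toluene (0.05 M), 110 °C, sealed tube
Reagents that add atoms: none
Why: Proposed new method: acid-catalysed alkoxy exchange between the primary allylic alcohol and 8 gives, through the mixed ketal, the allyl dienyl ether, whose chair-like [3,3] sigmatropic (Claisen) shift forms C4–C4a and turns C1 into an exocyclic methylene, after which the β-methoxy group on the now quaternary C4a is expelled through the enol of the new C3 ketone to give the cross-conjugated trienone O=C3–C4=C4a–C8a=C1. The trienone then closes by thermal disrotatory oxa-6π electrocyclisation, the only ring-forming event, which re-forms the O2–C1 bond and gives the 2H-pyran. The closest known reaction types are the ketal Claisen rearrangement of allylic alcohols with 2-alkoxy-1,3-dienes (Saucy–Marbet type) and the Knoevenagel/oxa-6π route to fused 2H-pyrans, which have not been merged on the allylic alcohol of a vinylogous ester. No stereocentre is created, since C4a is sp3 only in passing, C6 and C7 are spectators and the E-propenyl geometry is carried over from 8. The step needs C–C bond formation at C4a, which the six-membered [3,3] array dictates, elimination towards C4, which is the only enolisable position of the C3 ketone, and the Z-trienone, into which the E isomer is funnelled by reversible acid-catalysed isomerisation because only the Z isomer can cyclise. Ring closure is secured thermodynamically, because it trades an unstabilised 2-methylene ketone for the push–pull dienol ether O2–C3=C4–C4a=C8a–C8=O.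

Step 17
Reactants: 27 (6S,7R)-6-[(tert-butyldimethylsilyl)oxy]-7-methyl-8-oxo-3-[(1E)-prop-1-en-1-yl]-5,6,7,8-tetrahydro-1H-isochromen-7-yl 2-methoxy-6-methyl-4-[(triisopropylsilyl)oxy]benzoate
Product: 28 (6S,7R)-6-hydroxy-7-methyl-8-oxo-3-[(1E)-prop-1-en-1-yl]-5,6,7,8-tetrahydro-1H-isochromen-7-yl 4-hydroxy-2-methoxy-6-methylbenzoate
Conditions: HF·pyridine, pyridine, THF, 0 °C to rt
Reagents that add atoms: none
Why: Pyridine-buffered fluoride desilylation should cleave both the aryl triisopropylsilyl and the secondary tert-butyldimethylsilyl ether without acid hydrolysis of the dienol ether or base-induced β-elimination of the C6 hydroxyl.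

**Compound list**

1 | 2,4-dihydroxy-6-methylbenzaldehyde | O=Cc1c(C)cc(O)cc1O | starting material
2 | 2-hydroxy-6-methyl-4-[(triisopropylsilyl)oxy]benzaldehyde | O=Cc1c(C)cc(O[Si](C(C)C)(C(C)C)C(C)C)cc1O | intermediate
3 | 2-methoxy-6-methyl-4-[(triisopropylsilyl)oxy]benzaldehyde | O=Cc1c(C)cc(O[Si](C(C)C)(C(C)C)C(C)C)cc1OC | intermediate
4 | 2-methoxy-6-methyl-4-[(triisopropylsilyl)oxy]benzoic acid | OC(=O)c1c(C)cc(O[Si](C(C)C)(C(C)C)C(C)C)cc1OC | intermediate
5 | 2-methoxy-6-methyl-4-[(triisopropylsilyl)oxy]benzoyl chloride | ClC(=O)c1c(C)cc(O[Si](C(C)C)(C(C)C)C(C)C)cc1OC | intermediate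
6 | tributyl(1-ethoxyvinyl)stannane | CCCC[Sn](CCCC)(CCCC)C(=C)OCC | starting material
7 | (E)-1-bromoprop-1-ene | C/C=C/Br | starting material
8 | (3E)-2-ethoxypenta-1,3-diene | C=C(OCC)/C=C/C | intermediate
9 | (R)-carvone, (5R)-2-methyl-5-(prop-1-en-2-yl)cyclohex-2-en-1-one | O=C1C(C)=CC[C@@H](C(C)=C)C1 | starting material
10 | (1R,4R,6R)-1-methyl-4-(prop-1-en-2-yl)-7-oxabicyclo[4.1.0]heptan-2-one (epoxide trans to isopropenyl) | O=C1[C@]2(C)O[C@@H]2C[C@@H](C(C)=C)C1 | intermediate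
11 | (2R,3S,5R)-2,3-dihydroxy-2-methyl-5-(prop-1-en-2-yl)cyclohexan-1-one | O=C1[C@](C)(O)[C@@H](O)C[C@@H](C(C)=C)C1 | intermediate
12 | (2R,3S,5R)-3-[(tert-butyldimethylsilyl)oxy]-2-hydroxy-2-methyl-5-(prop-1-en-2-yl)cyclohexan-1-one | O=C1[C@](C)(O)[C@@H](O[Si](C)(C)C(C)(C)C)C[C@@H](C(C)=C)C1 | intermediate
13 | methoxy hydroperoxide: (2R,3S,5R)-3-[(tert-butyldimethylsilyl)oxy]-2-hydroxy-5-(1-hydroperoxy-1-methoxyethyl)-2-methylcyclohexan-1-one, side-chain carbon as epimer mixture | O=C1[C@](C)(O)[C@@H](O[Si](C)(C)C(C)(C)C)C[C@@H](C(C)(OC)OO)C1 | intermediate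
14 | peracetate: (2R,3S,5R)-5-[1-(acetylperoxy)-1-methoxyethyl]-3-[(tert-butyldimethylsilyl)oxy]-2-hydroxy-2-methylcyclohexan-1-one, side-chain carbon as epimer mixture | O=C1[C@](C)(O)[C@@H](O[Si](C)(C)C(C)(C)C)C[C@@H](C(C)(OC)OOC(C)=O)C1 | intermediate
15 | (1R,3S,4R)-3-[(tert-butyldimethylsilyl)oxy]-4-hydroxy-4-methyl-5-oxocyclohexyl acetate | O=C1[C@](C)(O)[C@@H](O[Si](C)(C)C(C)(C)C)C[C@@H](OC(C)=O)C1 | intermediate
16 | aroyl triflate: 2-methoxy-6-methyl-4-[(triisopropylsilyl)oxy]benzoic trifluoromethanesulfonic anhydride | O=C(OS(=O)(=O)C(F)(F)F)c1c(C)cc(O[Si](C(C)C)(C(C)C)C(C)C)cc1OC | intermediate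
17 | (1R,2S,4R)-4-(acetyloxy)-2-[(tert-butyldimethylsilyl)oxy]-1-methyl-6-oxocyclohexyl 2-methoxy-6-methyl-4-[(triisopropylsilyl)oxy]benzoate | O=C1[C@](C)(OC(=O)c2c(C)cc(O[Si](C(C)C)(C(C)C)C(C)C)cc2OC)[C@@H](O[Si](C)(C)C(C)(C)C)C[C@@H](OC(C)=O)C1 | intermediate
18 | (1R,2S,4R)-2-[(tert-butyldimethylsilyl)oxy]-4-hydroxy-1-methyl-6-oxocyclohexyl 2-methoxy-6-methyl-4-[(triisopropylsilyl)oxy]benzoate | O=C1[C@](C)(OC(=O)c2c(C)cc(O[Si](C(C)C)(C(C)C)C(C)C)cc2OC)[C@@H](O[Si](C)(C)C(C)(C)C)C[C@@H](O)C1 | intermediate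
19 | (1R,2S)-2-[(tert-butyldimethylsilyl)oxy]-1-methyl-4,6-dioxocyclohexyl 2-methoxy-6-methyl-4-[(triisopropylsilyl)oxy]benzoate (diketo tautomer drawn) | O=C1[C@](C)(OC(=O)c2c(C)cc(O[Si](C(C)C)(C(C)C)C(C)C)cc2OC)[C@@H](O[Si](C)(C)C(C)(C)C)CC(=O)C1 | intermediate
20 | (1R,6S)-6-[(tert-butyldimethylsilyl)oxy]-4-methoxy-1-methyl-2-oxocyclohex-3-en-1-yl 2-methoxy-6-methyl-4-[(triisopropylsilyl)oxy]benzoate | O=C1[C@](C)(OC(=O)c2c(C)cc(O[Si](C(C)C)(C(C)C)C(C)C)cc2OC)[C@@H](O[Si](C)(C)C(C)(C)C)CC(OC)=C1 | intermediate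
21 | (1R,6S)-6-[(tert-butyldimethylsilyl)oxy]-3-iodo-4-methoxy-1-methyl-2-oxocyclohex-3-en-1-yl 2-methoxy-6-methyl-4-[(triisopropylsilyl)oxy]benzoate | O=C1[C@](C)(OC(=O)c2c(C)cc(O[Si](C(C)C)(C(C)C)C(C)C)cc2OC)[C@@H](O[Si](C)(C)C(C)(C)C)CC(OC)=C1I | intermediate
22 | (1R,6S)-6-[(tert-butyldimethylsilyl)oxy]-3-(hydroxymethyl)-4-methoxy-1-methyl-2-oxocyclohex-3-en-1-yl 2-methoxy-6-methyl-4-[(triisopropylsilyl)oxy]benzoate | O=C1[C@](C)(OC(=O)c2c(C)cc(O[Si](C(C)C)(C(C)C)C(C)C)cc2OC)[C@@H](O[Si](C)(C)C(C)(C)C)CC(OC)=C1CO | intermediate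
23 | mixed ketal: (1R,6S)-6-[(tert-butyldimethylsilyl)oxy]-3-({[(3E)-2-ethoxypent-3-en-2-yl]oxy}methyl)-4-methoxy-1-methyl-2-oxocyclohex-3-en-1-yl 2-methoxy-6-methyl-4-[(triisopropylsilyl)oxy]benzoate, ketal carbon as epimer mixture | O=C1[C@](C)(OC(=O)c2c(C)cc(O[Si](C(C)C)(C(C)C)C(C)C)cc2OC)[C@@H](O[Si](C)(C)C(C)(C)C)CC(OC)=C1COC(C)(OCC)/C=C/C | intermediate
24 | allyl dienyl ether: (1R,6S)-6-[(tert-butyldimethylsilyl)oxy]-4-methoxy-1-methyl-2-oxo-3-({[(3E)-penta-1,3-dien-2-yl]oxy}methyl)cyclohex-3-en-1-yl 2-methoxy-6-methyl-4-[(triisopropylsilyl)oxy]benzoate | O=C1[C@](C)(OC(=O)c2c(C)cc(O[Si](C(C)C)(C(C)C)C(C)C)cc2OC)[C@@H](O[Si](C)(C)C(C)(C)C)CC(OC)=C1COC(=C)/C=C/C | intermediate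
25 | Claisen ketone: (1R,2S)-2-[(tert-butyldimethylsilyl)oxy]-4-methoxy-1-methyl-5-methylidene-6-oxo-4-[(3E)-2-oxopent-3-en-1-yl]cyclohexyl 2-methoxy-6-methyl-4-[(triisopropylsilyl)oxy]benzoate, C4 as epimer mixture | O=C1[C@](C)(OC(=O)c2c(C)cc(O[Si](C(C)C)(C(C)C)C(C)C)cc2OC)[C@@H](O[Si](C)(C)C(C)(C)C)CC(OC)(CC(=O)/C=C/C)C1=C | intermediate
26 | oxatriene: (1R,2S,4Z)-2-[(tert-butyldimethylsilyl)oxy]-1-methyl-5-methylidene-6-oxo-4-[(3E)-2-oxopent-3-en-1-ylidene]cyclohexyl 2-methoxy-6-methyl-4-[(triisopropylsilyl)oxy]benzoate | O=C1[C@](C)(OC(=O)c2c(C)cc(O[Si](C(C)C)(C(C)C)C(C)C)cc2OC)[C@@H](O[Si](C)(C)C(C)(C)C)C/C(=C/C(=O)/C=C/C)C1=C | intermediate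
27 | (6S,7R)-6-[(tert-butyldimethylsilyl)oxy]-7-methyl-8-oxo-3-[(1E)-prop-1-en-1-yl]-5,6,7,8-tetrahydro-1H-isochromen-7-yl 2-methoxy-6-methyl-4-[(triisopropylsilyl)oxy]benzoate | C/C=C/C1=CC2=C(CO1)C(=O)[C@](C)(OC(=O)c3c(C)cc(O[Si](C(C)C)(C(C)C)C(C)C)cc3OC)[C@@H](O[Si](C)(C)C(C)(C)C)C2 | intermediate
28 | (6S,7R)-6-hydroxy-7-methyl-8-oxo-3-[(1E)-prop-1-en-1-yl]-5,6,7,8-tetrahydro-1H-isochromen-7-yl 4-hydroxy-2-methoxy-6-methylbenzoate | C/C=C/C1=CC2=C(CO1)C(=O)[C@](C)(OC(=O)c3c(C)cc(O)cc3OC)[C@@H](O)C2 | target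

**Step count and risks**

Total step count: 17 (steps 1–4 make the aroyl chloride, step 5 the dienyl ether, steps 6–17 the main line).
Longest linear sequence: 12 steps, from (R)-carvone 9 to target 28 (steps 6–17).

Steps most likely to fail:

Step 16 (proposed new method). The cascade may stall after the [3,3] shift, or the transient 2-methylene ketones may be diverted by Diels–Alder or Michael addition with the excess dienyl ether before elimination and ring closure. The fallback builds the pyran by cross-coupling and cycloisomerisation and sets out from dione 19. O-Triflation at the C4a oxygen (Tf2O, Et3N, CH2Cl2, −78 °C) should give (1R,6S)-6-[(tert-butyldimethylsilyl)oxy]-1-methyl-2-oxo-4-[(trifluoromethylsulfonyl)oxy]cyclohex-3-en-1-yl aroate F1. Sonogashira coupling with (E)-pent-3-en-1-yne (PdCl2(PPh3)2, CuI, Et3N, THF, rt) should give the enynone F2. α-Iodination (I2, pyridine, CH2Cl2) should give the 2-iodo enynone F3. Stille coupling with (tributylstannyl)methanol (Pd(PPh3)4, dioxane, 90 °C) should give the 2-(hydroxymethyl) enynone F4. AuCl3 (5 mol %, CH2Cl2, rt) should then trigger 6-endo-dig addition of the hydroxyl to the δ-carbon of the ynenone, which returns to the route at 27.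

Step 10. Acyl transfer to the congested tertiary α-ketol may be blocked sterically, or the β-acetoxy ketone may eliminate under the activating conditions. The fallback attaches a slim acyl group and builds the arene afterwards; it sets out from 15. Steglich esterification with but-2-ynoic acid (DCC, DMAP, CH2Cl2) should give the tertiary but-2-ynoate F5. Diels–Alder addition of 1-methoxy-1,3-bis(trimethylsilyloxy)buta-1,3-diene (toluene, 110 °C), aromatisation with loss of trimethylsilanol and a mild fluoride work-up should give the 4-hydroxy-2-methoxy-6-methylbenzoate F6; the polarity of the two partners sets the substitution pattern. Silylation of the phenol (TIPSCl, imidazole, DMF) returns to the route at 17.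

Step 15. Transmetalation of an sp3 tin group onto a tetrasubstituted vinylpalladium species is slow and may be outrun by protodeiodination. The fallback introduces C1 at the aldehyde level and sets out from 20. Vilsmeier–Haack formylation at C8a (POCl3, DMF, 0 °C) should give the 3-formyl vinylogous ester F7. Luche reduction of the aldehyde (NaBH4, CeCl3·7H2O, MeOH, −78 °C) returns to the route at 22.

**Further compounds**

F1 | step 16 | (1R,6S)-6-[(tert-butyldimethylsilyl)oxy]-1-methyl-2-oxo-4-[(trifluoromethylsulfonyl)oxy]cyclohex-3-en-1-yl 2-methoxy-6-methyl-4-[(triisopropylsilyl)oxy]benzoate | O=C1[C@](C)(OC(=O)c2c(C)cc(O[Si](C(C)C)(C(C)C)C(C)C)cc2OC)[C@@H](O[Si](C)(C)C(C)(C)C)CC(OS(=O)(=O)C(F)(F)F)=C1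
F2 | step 16 | (1R,6S)-6-[(tert-butyldimethylsilyl)oxy]-1-methyl-2-oxo-4-[(3E)-pent-3-en-1-yn-1-yl]cyclohex-3-en-1-yl 2-methoxy-6-methyl-4-[(triisopropylsilyl)oxy]benzoate | O=C1[C@](C)(OC(=O)c2c(C)cc(O[Si](C(C)C)(C(C)C)C(C)C)cc2OC)[C@@H](O[Si](C)(C)C(C)(C)C)CC(C#C/C=C/C)=C1
F3 | step 16 | (1R,6S)-6-[(tert-butyldimethylsilyl)oxy]-3-iodo-1-methyl-2-oxo-4-[(3E)-pent-3-en-1-yn-1-yl]cyclohex-3-en-1-yl 2-methoxy-6-methyl-4-[(triisopropylsilyl)oxy]benzoate | O=C1[C@](C)(OC(=O)c2c(C)cc(O[Si](C(C)C)(C(C)C)C(C)C)cc2OC)[C@@H](O[Si](C)(C)C(C)(C)C)CC(C#C/C=C/C)=C1I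
F4 | step 16 | (1R,6S)-6-[(tert-butyldimethylsilyl)oxy]-3-(hydroxymethyl)-1-methyl-2-oxo-4-[(3E)-pent-3-en-1-yn-1-yl]cyclohex-3-en-1-yl 2-methoxy-6-methyl-4-[(triisopropylsilyl)oxy]benzoate | O=C1[C@](C)(OC(=O)c2c(C)cc(O[Si](C(C)C)(C(C)C)C(C)C)cc2OC)[C@@H](O[Si](C)(C)C(C)(C)C)CC(C#C/C=C/C)=C1CO
F5 | step 10 | (1R,2S,4R)-4-(acetyloxy)-2-[(tert-butyldimethylsilyl)oxy]-1-methyl-6-oxocyclohexyl but-2-ynoate | O=C1[C@](C)(OC(=O)C#CC)[C@@H](O[Si](C)(C)C(C)(C)C)C[C@@H](OC(C)=O)C1
F6 | step 10 | (1R,2S,4R)-4-(acetyloxy)-2-[(tert-butyldimethylsilyl)oxy]-1-methyl-6-oxocyclohexyl 4-hydroxy-2-methoxy-6-methylbenzoate | O=C1[C@](C)(OC(=O)c2c(C)cc(O)cc2OC)[C@@H](O[Si](C)(C)C(C)(C)C)C[C@@H](OC(C)=O)C1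
F7 | step 15 | (1R,6S)-6-[(tert-butyldimethylsilyl)oxy]-3-formyl-4-methoxy-1-methyl-2-oxocyclohex-3-en-1-yl 2-methoxy-6-methyl-4-[(triisopropylsilyl)oxy]benzoate | O=C1[C@](C)(OC(=O)c2c(C)cc(O[Si](C(C)C)(C(C)C)C(C)C)cc2OC)[C@@H](O[Si](C)(C)C(C)(C)C)CC(OC)=C1C=O
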